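**Retrosynthetic overview**
1. Target 32 ⇐ CBS reduction of the C7 enone 31 ⇐ oxidation of the Nozaki–Hiyama–Kishi macrocyclisation product 30 (C6–C7 bond, ten-membered ring closed last) from iodo-aldehyde 28.
2. 28 ⇐ Mitsunobu angeloylation with inversion at C4 of the Barbier adduct 23.
3. Key union: zinc Barbier allylation of 3-iodobut-3-enal 21 by the bromobutenolide 18 (C3a–C4 bond; C3a and C4 set; α-methylene lactone unveiled).
4. 18 ⇐ ring-closing metathesis of 2-(bromomethyl)acrylate 17 ⇐ anti-diol monoacetate 14 ⇐ Brown alkoxyallylation of (E)-enal 5, then oxidation and chelation-controlled reduction.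
5. Ring order: butenolide (step 12), then the ten-membered carbocycle (step 19).

Locants C3a, C4, C7, C11 and C11a are those of the cyclodeca[b]furan name of 32.

Assumption: the Barbier adduct 23 has the (1R) carbinol configuration that a closed chair transition state predicts (opposite to the target at C4), so the angelate is introduced with inversion in step 16.

**Step 1**
Reactants: 1 propane-1,3-diol
Product: 2 3-[(tert-butyldiphenylsilyl)oxy]propan-1-ol
Conditions: TBDPSCl (1 equiv), imidazole, 1 (5 equiv), THF, 0 °C to rt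
Reagents that add atoms: tert-butyl(chloro)diphenylsilane CC(C)(C)[Si](Cl)(c1ccccc1)c1ccccc1
Why: Statistical monosilylation of an excess of the symmetric diol gives the mono silyl ether cleanly (silyl ether formation).

**Step 2**
Reactants: 2 3-[(tert-butyldiphenylsilyl)oxy]propan-1-ol
Product: 3 3-[(tert-butyldiphenylsilyl)oxy]propanal
Conditions: PhI(OAc)2, TEMPO (10 mol %), CH2Cl2, rt
Reagents that add atoms: none
Why: TEMPO-catalysed oxidation takes the primary alcohol to the aldehyde without over-oxidation or β-elimination.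

**Step 3**
Reactants: 3 3-[(tert-butyldiphenylsilyl)oxy]propanal; 4 2-(triphenyl-λ5-phosphanylidene)propanal
Product: 5 (2E)-5-[(tert-butyldiphenylsilyl)oxy]-2-methylpent-2-enal
Conditions: toluene, 90 °C
Reagents that add atoms: none
Why: Wittig olefination with a stabilised ylide gives the (E)-trisubstituted enal, which fixes the geometry of the ring alkene (C9=C10) for the whole route.

**Step 4**
Reactants: 6 prop-2-en-1-ol
Product: 7 3-(methoxymethoxy)prop-1-ene
Conditions: MOMCl, i-Pr2NEt, CH2Cl2, 0 °C to rt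
Reagents that add atoms: chloromethyl methyl ether COCCl
Why: O-alkylation gives the allyl MOM ether needed for γ-alkoxyallyl metalation (acetal protection).

**Step 5**
Reactants: 7 3-(methoxymethoxy)prop-1-ene; 5 (2E)-5-[(tert-butyldiphenylsilyl)oxy]-2-methylpent-2-enal
Product: 10 (3R,4R,5E)-8-[(tert-butyldiphenylsilyl)oxy]-3-(methoxymethoxy)-5-methylocta-1,5-dien-4-ol, via (Z)-3-(methoxymethoxy)allylbis(isopinocampheyl)borane 8 (not isolated), via bis(isopinocampheyl)borinate ester 9 (not isolated)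
Conditions: 7, s-BuLi, THF, −78 °C; (−)-Ipc2BOMe [from (+)-α-pinene]; BF3·OEt2; 5, −78 °C; then NaOH, H2O2, 0 °C to rt
Reagents that add atoms: none
Why: Brown alkoxyallylboration: the (Z)-γ-alkoxyallylborane adds through a closed chair transition state (syn) to the Si face of the aldehyde, setting C3 (future C11a) as R; C4 is corrected in steps 6 and 7.

**Step 6**
Reactants: 10 (3R,4R,5E)-8-[(tert-butyldiphenylsilyl)oxy]-3-(methoxymethoxy)-5-methylocta-1,5-dien-4-ol
Product: 11 (3R,5E)-8-[(tert-butyldiphenylsilyl)oxy]-3-(methoxymethoxy)-5-methylocta-1,5-dien-4-one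
Conditions: Dess–Martin periodinane, NaHCO3, CH2Cl2, 0 °C; used without chromatography
Reagents that add atoms: none
Why: Buffered Dess–Martin oxidation of the allylic alcohol gives the enone without epimerising or conjugating the sensitive α-alkoxy centre.

**Step 7**
Reactants: 11 (3R,5E)-8-[(tert-butyldiphenylsilyl)oxy]-3-(methoxymethoxy)-5-methylocta-1,5-dien-4-one
Product: 12 (3R,4S,5E)-8-[(tert-butyldiphenylsilyl)oxy]-3-(methoxymethoxy)-5-methylocta-1,5-dien-4-ol
Conditions: Zn(BH4)2, Et2O, −30 °C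
Reagents that add atoms: none
Why: Cram-chelate 1,2-reduction: zinc bridges the ketone and the α-MOM oxygen and hydride enters from the side of the α-hydrogen, giving the 3,4-anti (4S) alcohol, the C11 configuration of the target.

**Step 8**
Reactants: 12 (3R,4S,5E)-8-[(tert-butyldiphenylsilyl)oxy]-3-(methoxymethoxy)-5-methylocta-1,5-dien-4-ol
Product: 13 (3R,4S,5E)-8-[(tert-butyldiphenylsilyl)oxy]-3-(methoxymethoxy)-5-methylocta-1,5-dien-4-yl acetate
Conditions: Ac2O, pyridine, DMAP (cat.), CH2Cl2, 0 °C to rt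
Reagents that add atoms: acetic anhydride CC(=O)OC(C)=O
Why: Acylation installs the C11 acetate of the target early, and it then serves as the protecting group.

**Step 9**
Reactants: 13 (3R,4S,5E)-8-[(tert-butyldiphenylsilyl)oxy]-3-(methoxymethoxy)-5-methylocta-1,5-dien-4-yl acetate
Product: 14 (3R,4S,5E)-8-[(tert-butyldiphenylsilyl)oxy]-3-hydroxy-5-methylocta-1,5-dien-4-yl acetate
Conditions: Me2BBr, CH2Cl2, −78 °C; then THF/sat. aq. NaHCO3; used at once
Reagents that add atoms: none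
Why: Lewis-acid cleavage of the MOM acetal at −78 °C spares the acetate, the silyl ether and the alkenes; immediate use limits 1,2-acetyl migration.

**Step 10**
Reactants: 15 2-(bromomethyl)prop-2-enoic acid
Product: 16 2-(bromomethyl)prop-2-enoyl chloride
Conditions: (COCl)2, DMF (cat.), CH2Cl2, 0 °C to rt; concentrate
Reagents that add atoms: oxalyl chloride O=C(Cl)C(=O)Cl
Why: Vilsmeier-type activation gives the acid chloride, so the ester can be made without a nucleophilic catalyst that would attack the allylic bromide.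

**Step 11**
Reactants: 14 (3R,4S,5E)-8-[(tert-butyldiphenylsilyl)oxy]-3-hydroxy-5-methylocta-1,5-dien-4-yl acetate; 16 2-(bromomethyl)prop-2-enoyl chloride
Product: 17 (3R,4S,5E)-4-(acetyloxy)-8-[(tert-butyldiphenylsilyl)oxy]-5-methylocta-1,5-dien-3-yl 2-(bromomethyl)prop-2-enoate
Conditions: 2,6-lutidine, CH2Cl2, −40 to 0 °C
Reagents that add atoms: none
Why: O-acylation with a hindered, non-nucleophilic base avoids SN2' attack on the allylic bromide and acetyl migration.

**Step 12**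
Reactants: 17 (3R,4S,5E)-4-(acetyloxy)-8-[(tert-butyldiphenylsilyl)oxy]-5-methylocta-1,5-dien-3-yl 2-(bromomethyl)prop-2-enoate
Product: 18 (1S,2E)-1-[(2R)-4-(bromomethyl)-5-oxo-2,5-dihydrofuran-2-yl]-5-[(tert-butyldiphenylsilyl)oxy]-2-methylpent-2-en-1-yl acetate
Conditions: second-generation Grubbs catalyst (H2IMes)(PCy3)Cl2Ru=CHPh (10 mol %), toluene (5 mM), 80 °C
Reagents that add atoms: none
Why: Ring-closing metathesis between the vinyl group and the acrylate closes the butenolide with loss of ethene; the trisubstituted side-chain alkene does not take part.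

**Step 13**
Reactants: 19 but-3-yn-1-ol
Product: 20 3-iodobut-3-en-1-ol
Conditions: NaI, TMSCl, H2O, MeCN, rt
Reagents that add atoms: sodium iodide [Na+].[I-]
Why: Markovnikov hydroiodination of the terminal alkyne with HI made in the flask gives the 2-iodoalkene.

**Step 14**
Reactants: 20 3-iodobut-3-en-1-ol
Product: 21 3-iodobut-3-enal
Conditions: Dess–Martin periodinane, NaHCO3, CH2Cl2, 0 °C; used crude at once
Reagents that add atoms: none
Why: Neutral oxidation gives the labile β,γ-unsaturated aldehyde without conjugation, provided it is not stored.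

**Step 15**
Reactants: 18 (1S,2E)-1-[(2R)-4-(bromomethyl)-5-oxo-2,5-dihydrofuran-2-yl]-5-[(tert-butyldiphenylsilyl)oxy]-2-methylpent-2-en-1-yl acetate; 21 3-iodobut-3-enal (2.5 equiv)
Product: 23 (1S,2E)-5-[(tert-butyldiphenylsilyl)oxy]-1-{(2R,3S)-3-[(1R)-1-hydroxy-3-iodobut-3-en-1-yl]-4-methylidene-5-oxooxolan-2-yl}-2-methylpent-2-en-1-yl acetate, via allylzinc bromide 22 (not isolated)
Conditions: Zn powder, THF/sat. aq. NH4Cl, 0 °C to rt
Reagents that add atoms: none
Why: Zinc Barbier carbonyl allylation (SE2'): the ring γ-carbon attacks anti to the side chain on C5 of the butenolide (2,3-trans lactone, C3a), and the ring-locked (E)-type allylzinc in a Zimmerman–Traxler chair with the aldehyde substituent equatorial gives the (1R) carbinol.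

**Step 16**
Reactants: 23 (Barbier adduct as named in step 15); 24 (2Z)-2-methylbut-2-enoic acid (angelic acid)
Product: 26 (1S)-1-[(2R,3S)-2-{(1S,2E)-1-(acetyloxy)-5-[(tert-butyldiphenylsilyl)oxy]-2-methylpent-2-en-1-yl}-4-methylidene-5-oxooxolan-3-yl]-3-iodobut-3-en-1-yl (2Z)-2-methylbut-2-enoate, via alkoxyphosphonium angelate 25 (not isolated)
Conditions: PPh3, DIAD, toluene, 0 °C to rt
Reagents that add atoms: none
Why: Mitsunobu esterification: SN2 displacement of the alkoxyphosphonium by angelate inverts the carbinol to the (S) configuration of C4, and since the acid is never made into an acyl donor its Z geometry is not scrambled.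

**Step 17**
Reactants: 26 (angelate silyl ether as named in step 16)
Product: 27 (1S)-1-{(2R,3S)-2-[(1S,2E)-1-(acetyloxy)-5-hydroxy-2-methylpent-2-en-1-yl]-4-methylidene-5-oxooxolan-3-yl}-3-iodobut-3-en-1-yl (2Z)-2-methylbut-2-enoate
Conditions: HF·pyridine, pyridine, THF, 0 °C to rt
Reagents that add atoms: none
Why: Buffered fluoride desilylation frees the primary alcohol without base, so the esters and the α-methylene lactone survive.

**Step 18**
Reactants: 27 (primary alcohol as named in step 17)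
Product: 28 (1S)-1-{(2R,3S)-2-[(1S,2E)-1-(acetyloxy)-2-methyl-5-oxopent-2-en-1-yl]-4-methylidene-5-oxooxolan-3-yl}-3-iodobut-3-en-1-yl (2Z)-2-methylbut-2-enoate
Conditions: Dess–Martin periodinane, NaHCO3, CH2Cl2, 0 °C; used at once
Reagents that add atoms: none
Why: Neutral oxidation gives the β,γ-unsaturated aldehyde without moving the trisubstituted alkene into conjugation.

**Step 19**
Reactants: 28 (iodo-aldehyde as named in step 18)
Product: 30 (3aS,4S,9E,11S,11aR)-11-(acetyloxy)-7-hydroxy-10-methyl-3,6-dimethylidene-2-oxo-2,3,3a,4,5,6,7,8,11,11a-decahydrocyclodeca[b]furan-4-yl (2Z)-2-methylbut-2-enoate (both C7 epimers), via alkenylchromium dichloride 29 (not isolated)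
Conditions: CrCl2 (10 equiv), NiCl2 (5 mol %), DMSO/THF, 2 mM (slow addition), rt
Reagents that add atoms: none
Why: Nozaki–Hiyama–Kishi reaction: zerovalent nickel inserts into the C–I bond, the alkenyl group passes to chromium and adds 1,2 to the aldehyde under high dilution, closing the ten-membered ring; C7 forms without reliable control and is reset in steps 20 and 21.

**Step 20**
Reactants: 30 (macrocyclic allylic alcohol, C7 epimers)
Product: 31 (3aS,4S,9E,11S,11aR)-11-(acetyloxy)-10-methyl-3,6-dimethylidene-2,7-dioxo-2,3,3a,4,5,6,7,8,11,11a-decahydrocyclodeca[b]furan-4-yl (2Z)-2-methylbut-2-enoate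
Conditions: Dess–Martin periodinane, NaHCO3, CH2Cl2, 0 °C to rt
Reagents that add atoms: none
Why: Oxidation of the allylic alcohol converges both epimers on one enone under non-basic conditions that leave the skipped alkene in place.

**Step 21**
Reactants: 31 (enone as named in step 20)
Product: 32 (3aS,4S,7S,9E,11S,11aR)-11-(acetyloxy)-7-hydroxy-10-methyl-3,6-dimethylidene-2-oxo-2,3,3a,4,5,6,7,8,11,11a-decahydrocyclodeca[b]furan-4-yl (2Z)-2-methylbut-2-enoate (target)
Conditions: (R)-Me-CBS [(R)-1-methyl-3,3-diphenyltetrahydro-1H,3H-pyrrolo[1,2-c][1,3,2]oxazaborole] (1 equiv), catecholborane, toluene, −78 °C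
Reagents that add atoms: none
Why: Corey–Bakshi–Shibata reduction: the branched alkenyl side of the ketone acts as the large group, so the (R)-catalyst delivers hydride to give the (7S)-alcohol, 1,2-selectively and without touching the lactone or esters.

**Compound list**
1 | propane-1,3-diol | OCCCO | starting material
2 | 3-[(tert-butyldiphenylsilyl)oxy]propan-1-ol | OCCCO[Si](c1ccccc1)(c1ccccc1)C(C)(C)C | intermediate
3 | 3-[(tert-butyldiphenylsilyl)oxy]propanal | O=CCCO[Si](c1ccccc1)(c1ccccc1)C(C)(C)C | intermediate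
4 | 2-(triphenyl-λ5-phosphanylidene)propanal | CC(C=O)=P(c1ccccc1)(c1ccccc1)c1ccccc1 | starting material
5 | (2E)-5-[(tert-butyldiphenylsilyl)oxy]-2-methylpent-2-enal | O=C/C(C)=C/CCO[Si](c1ccccc1)(c1ccccc1)C(C)(C)C | intermediate
6 | prop-2-en-1-ol | C=CCO | starting material
7 | 3-(methoxymethoxy)prop-1-ene | C=CCOCOC | intermediate
8 | [(2Z)-3-(methoxymethoxy)prop-2-en-1-yl]bis(isopinocampheyl)borane, Ipc from (+)-α-pinene | COCO/C=C\CB([C@@H]1C[C@@H]2C[C@H]([C@H]1C)C2(C)C)[C@@H]1C[C@@H]2C[C@H]([C@H]1C)C2(C)C | intermediate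
9 | bis(isopinocampheyl)borinate ester of 10 | C=C[C@@H](OCOC)[C@H](OB([C@@H]1C[C@@H]2C[C@H]([C@H]1C)C2(C)C)[C@@H]1C[C@@H]2C[C@H]([C@H]1C)C2(C)C)/C(C)=C/CCO[Si](c1ccccc1)(c1ccccc1)C(C)(C)C | intermediate
10 | (3R,4R,5E)-8-[(tert-butyldiphenylsilyl)oxy]-3-(methoxymethoxy)-5-methylocta-1,5-dien-4-ol | C=C[C@@H](OCOC)[C@H](O)/C(C)=C/CCO[Si](c1ccccc1)(c1ccccc1)C(C)(C)C | intermediate
11 | (3R,5E)-8-[(tert-butyldiphenylsilyl)oxy]-3-(methoxymethoxy)-5-methylocta-1,5-dien-4-one | C=C[C@@H](OCOC)C(=O)/C(C)=C/CCO[Si](c1ccccc1)(c1ccccc1)C(C)(C)C | intermediate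
12 | (3R,4S,5E)-8-[(tert-butyldiphenylsilyl)oxy]-3-(methoxymethoxy)-5-methylocta-1,5-dien-4-ol | C=C[C@@H](OCOC)[C@@H](O)/C(C)=C/CCO[Si](c1ccccc1)(c1ccccc1)C(C)(C)C | intermediate
13 | (3R,4S,5E)-8-[(tert-butyldiphenylsilyl)oxy]-3-(methoxymethoxy)-5-methylocta-1,5-dien-4-yl acetate | C=C[C@@H](OCOC)[C@@H](OC(C)=O)/C(C)=C/CCO[Si](c1ccccc1)(c1ccccc1)C(C)(C)C | intermediate
14 | (3R,4S,5E)-8-[(tert-butyldiphenylsilyl)oxy]-3-hydroxy-5-methylocta-1,5-dien-4-yl acetate | C=C[C@@H](O)[C@@H](OC(C)=O)/C(C)=C/CCO[Si](c1ccccc1)(c1ccccc1)C(C)(C)C | intermediate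
15 | 2-(bromomethyl)prop-2-enoic acid | C=C(CBr)C(=O)O | starting material
16 | 2-(bromomethyl)prop-2-enoyl chloride | C=C(CBr)C(Cl)=O | intermediate
17 | (3R,4S,5E)-4-(acetyloxy)-8-[(tert-butyldiphenylsilyl)oxy]-5-methylocta-1,5-dien-3-yl 2-(bromomethyl)prop-2-enoate | C=C[C@@H](OC(=O)C(=C)CBr)[C@@H](OC(C)=O)/C(C)=C/CCO[Si](c1ccccc1)(c1ccccc1)C(C)(C)C | intermediate
18 | (1S,2E)-1-[(2R)-4-(bromomethyl)-5-oxo-2,5-dihydrofuran-2-yl]-5-[(tert-butyldiphenylsilyl)oxy]-2-methylpent-2-en-1-yl acetate | O=C1O[C@H](C=C1CBr)[C@@H](OC(C)=O)/C(C)=C/CCO[Si](c2ccccc2)(c2ccccc2)C(C)(C)C | intermediate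
19 | but-3-yn-1-ol | C#CCCO | starting material
20 | 3-iodobut-3-en-1-ol | C=C(I)CCO | intermediate
21 | 3-iodobut-3-enal | C=C(I)CC=O | intermediate
22 | allylzinc bromide formed from 18 (zinc on the former bromomethyl carbon) | Br[Zn]CC1=C[C@@H](OC1=O)[C@@H](OC(C)=O)/C(C)=C/CCO[Si](c2ccccc2)(c2ccccc2)C(C)(C)C | intermediate
23 | (1S,2E)-5-[(tert-butyldiphenylsilyl)oxy]-1-{(2R,3S)-3-[(1R)-1-hydroxy-3-iodobut-3-en-1-yl]-4-methylidene-5-oxooxolan-2-yl}-2-methylpent-2-en-1-yl acetate | C=C1C(=O)O[C@H]([C@@H]1[C@H](O)CC(I)=C)[C@@H](OC(C)=O)/C(C)=C/CCO[Si](c2ccccc2)(c2ccccc2)C(C)(C)C | intermediate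
24 | (2Z)-2-methylbut-2-enoic acid (angelic acid) | C/C=C(/C)C(=O)O | starting material
25 | alkoxytriphenylphosphonium salt of 23 with angelate counter-ion | C=C1C(=O)O[C@H]([C@@H]1[C@H](O[P+](c2ccccc2)(c2ccccc2)c2ccccc2)CC(I)=C)[C@@H](OC(C)=O)/C(C)=C/CCO[Si](c2ccccc2)(c2ccccc2)C(C)(C)C.C/C=C(/C)C(=O)[O-] | intermediate
26 | (1S)-1-[(2R,3S)-2-{(1S,2E)-1-(acetyloxy)-5-[(tert-butyldiphenylsilyl)oxy]-2-methylpent-2-en-1-yl}-4-methylidene-5-oxooxolan-3-yl]-3-iodobut-3-en-1-yl (2Z)-2-methylbut-2-enoate | C=C1C(=O)O[C@H]([C@@H]1[C@@H](OC(=O)/C(C)=C\C)CC(I)=C)[C@@H](OC(C)=O)/C(C)=C/CCO[Si](c2ccccc2)(c2ccccc2)C(C)(C)C | intermediate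
27 | (1S)-1-{(2R,3S)-2-[(1S,2E)-1-(acetyloxy)-5-hydroxy-2-methylpent-2-en-1-yl]-4-methylidene-5-oxooxolan-3-yl}-3-iodobut-3-en-1-yl (2Z)-2-methylbut-2-enoate | C=C1C(=O)O[C@H]([C@@H]1[C@@H](OC(=O)/C(C)=C\C)CC(I)=C)[C@@H](OC(C)=O)/C(C)=C/CCO | intermediate
28 | (1S)-1-{(2R,3S)-2-[(1S,2E)-1-(acetyloxy)-2-methyl-5-oxopent-2-en-1-yl]-4-methylidene-5-oxooxolan-3-yl}-3-iodobut-3-en-1-yl (2Z)-2-methylbut-2-enoate | C=C1C(=O)O[C@H]([C@@H]1[C@@H](OC(=O)/C(C)=C\C)CC(I)=C)[C@@H](OC(C)=O)/C(C)=C/CC=O | intermediate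
29 | alkenylchromium dichloride formed from 28 (chromium in place of iodine) | C=C1C(=O)O[C@H]([C@@H]1[C@@H](OC(=O)/C(C)=C\C)CC(=C)[Cr](Cl)Cl)[C@@H](OC(C)=O)/C(C)=C/CC=O | intermediate
30 | (3aS,4S,9E,11S,11aR)-11-(acetyloxy)-7-hydroxy-10-methyl-3,6-dimethylidene-2-oxo-2,3,3a,4,5,6,7,8,11,11a-decahydrocyclodeca[b]furan-4-yl (2Z)-2-methylbut-2-enoate, both C7 epimers | C=C1C(=O)O[C@@H]2[C@@H]1[C@@H](OC(=O)/C(C)=C\C)CC(=C)C(O)C/C=C(\C)[C@@H]2OC(C)=O | intermediate
31 | (3aS,4S,9E,11S,11aR)-11-(acetyloxy)-10-methyl-3,6-dimethylidene-2,7-dioxo-2,3,3a,4,5,6,7,8,11,11a-decahydrocyclodeca[b]furan-4-yl (2Z)-2-methylbut-2-enoate | C=C1C(=O)O[C@@H]2[C@@H]1[C@@H](OC(=O)/C(C)=C\C)CC(=C)C(=O)C/C=C(\C)[C@@H]2OC(C)=O | intermediate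
32 | (3aS,4S,7S,9E,11S,11aR)-11-(acetyloxy)-7-hydroxy-10-methyl-3,6-dimethylidene-2-oxo-2,3,3a,4,5,6,7,8,11,11a-decahydrocyclodeca[b]furan-4-yl (2Z)-2-methylbut-2-enoate | C=C1C(=O)O[C@@H]2[C@@H]1[C@@H](OC(=O)/C(C)=C\C)CC(=C)[C@@H](O)C/C=C(\C)[C@@H]2OC(C)=O | target

**Total step count:** 21 steps.
**Longest linear sequence:** 17 steps from propane-1,3-diol (steps 1, 2, 3, 5, 6, 7, 8, 9, 11, 12, 15, 16, 17, 18, 19, 20, 21).

**Three steps most likely to fail**

Step 19 (ten-membered ring closure by Nozaki–Hiyama–Kishi reaction). The ring is strained and oligomerisation can win. The fallback sets out from 27 and returns at 31. Alcohol 27 is oxidised through aldehyde 28 (Dess–Martin periodinane) and then with NaClO2, NaH2PO4 and 2-methylbut-2-ene to the carboxylic acid F1. The acid is condensed with thiophenol (DCC, cat. DMAP) to the S-phenyl thioester F2. Iodine is exchanged for tin (Me3SnSnMe3, Pd(PPh3)4, THF) to give the alkenylstannane F3. The ring is then closed by a palladium-catalysed, copper-mediated thioester–stannane ketone synthesis (Pd2(dba)3, tri(2-furyl)phosphine, CuO2PPh2, THF, high dilution). This gives enone 31 directly and bypasses steps 19 and 20.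

Step 16 (Mitsunobu angeloylation with inversion at a hindered carbinol). Elimination or no reaction is possible. The fallback sets out from 23 and returns at 26. Mitsunobu inversion with the smaller, more acidic formic acid (PPh3, DIAD, THF) gives the inverted formate F4. Brief methanolysis (KHCO3, MeOH, 0 °C) frees the (1S)-alcohol F5. This is acylated with retention by angelic acid 24 under Yamaguchi conditions (2,4,6-trichlorobenzoyl chloride, Et3N, toluene, 80 °C) to give 26.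

Step 12 (metathesis of an electron-poor, allylic-bromide-bearing acrylate). The catalyst may stall or the bromide may degrade. The fallback sets out from 14 and returns at 18. Alcohol 14 is acylated with acryloyl chloride (i-Pr2NEt, CH2Cl2, −78 °C) to the acrylate ester F6. A Morita–Baylis–Hillman reaction with aqueous formaldehyde (DABCO, dioxane/water) gives the 2-(hydroxymethyl)acrylate ester F7. Metathesis of this bromide-free substrate (same ruthenium catalyst) gives the 3-(hydroxymethyl)butenolide F8. Appel bromination (CBr4, PPh3, CH2Cl2, 0 °C) then gives 18.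

**Further compounds**
F1 | step 19 | (3E,5S)-5-(acetyloxy)-5-[(2R,3S)-3-{(1S)-3-iodo-1-[(2Z)-2-methylbut-2-enoyloxy]but-3-en-1-yl}-4-methylidene-5-oxooxolan-2-yl]-4-methylpent-3-enoic acid | C=C1C(=O)O[C@H]([C@@H]1[C@@H](OC(=O)/C(C)=C\C)CC(I)=C)[C@@H](OC(C)=O)/C(C)=C/CC(=O)O
F2 | step 19 | S-phenyl thioester of F1 | C=C1C(=O)O[C@H]([C@@H]1[C@@H](OC(=O)/C(C)=C\C)CC(I)=C)[C@@H](OC(C)=O)/C(C)=C/CC(=O)Sc2ccccc2
F3 | step 19 | S-phenyl thioester of F1 with trimethylstannyl in place of iodine | C=C1C(=O)O[C@H]([C@@H]1[C@@H](OC(=O)/C(C)=C\C)CC(=C)[Sn](C)(C)C)[C@@H](OC(C)=O)/C(C)=C/CC(=O)Sc2ccccc2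
F4 | step 16 | (1S)-formate of the C4 epimer of 23 | C=C1C(=O)O[C@H]([C@@H]1[C@@H](OC=O)CC(I)=C)[C@@H](OC(C)=O)/C(C)=C/CCO[Si](c2ccccc2)(c2ccccc2)C(C)(C)C
F5 | step 16 | (1S,2E)-5-[(tert-butyldiphenylsilyl)oxy]-1-{(2R,3S)-3-[(1S)-1-hydroxy-3-iodobut-3-en-1-yl]-4-methylidene-5-oxooxolan-2-yl}-2-methylpent-2-en-1-yl acetate | C=C1C(=O)O[C@H]([C@@H]1[C@@H](O)CC(I)=C)[C@@H](OC(C)=O)/C(C)=C/CCO[Si](c2ccccc2)(c2ccccc2)C(C)(C)C
F6 | step 12 | (3R,4S,5E)-4-(acetyloxy)-8-[(tert-butyldiphenylsilyl)oxy]-5-methylocta-1,5-dien-3-yl prop-2-enoate | C=C[C@@H](OC(=O)C=C)[C@@H](OC(C)=O)/C(C)=C/CCO[Si](c1ccccc1)(c1ccccc1)C(C)(C)C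
F7 | step 12 | (3R,4S,5E)-4-(acetyloxy)-8-[(tert-butyldiphenylsilyl)oxy]-5-methylocta-1,5-dien-3-yl 2-(hydroxymethyl)prop-2-enoate | C=C[C@@H](OC(=O)C(=C)CO)[C@@H](OC(C)=O)/C(C)=C/CCO[Si](c1ccccc1)(c1ccccc1)C(C)(C)C
F8 | step 12 | (1S,2E)-5-[(tert-butyldiphenylsilyl)oxy]-1-[(2R)-4-(hydroxymethyl)-5-oxo-2,5-dihydrofuran-2-yl]-2-methylpent-2-en-1-yl acetate | O=C1O[C@H](C=C1CO)[C@@H](OC(C)=O)/C(C)=C/CCO[Si](c2ccccc2)(c2ccccc2)C(C)(C)C
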